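The readings are simulated for substances that don't exist; scatter was added.

Tuesday's readings show 81.8% of the partner kept as target: this kept share K, the plateau amount of target over the amount of partner charged, is the ratio of two amounts.

all flasks: substrate 0.20 M

|  | partner | initiator | temperature | remark | time |
|---|---|---|---|---|---|
| Tuesday's | 0.19 M | 1 mM | 60 °C | the very flask that is asked about, followed so far |  |
| Monday's | 0.095 M | 1 mM | 66 °C | run made earlier |  |
| flask | 0.190 M | 1.0 mM | 60 °C |  | 80 min |

- Tuesday's (time / min: target / %, substrate / %): 8.00: 49.6, 50.1; 20.0: 75.7, 23.5; 40.0: 77.4, 21.2; 60.0: 78.0, 21.1; 80.0: 77.8, 20.9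
- Monday's (time / min: target / %, substrate / %): 0.250: 3.0, 96.4; 0.500: 5.9, 94.6; 0.833: 10.5, 90.2; 1.50: 17.2, 83.0; 3.00: 28.7, 71.1

(scatter of a reading: 0.5 percentage points)

- spring: at 80 min take out 90% of the target then present, then wait 40 min
- autumn: at 80 min raise the temperature by 25 K, then wait 40 min
- dawn: change nothing and wait 40 min more
- dusk: at 80 min add partner, 100% of the amount charged, then wait 40 min

- percent here means substrate units held: one ended chains A or self-condensation product counts as two
- target taken out counts as made
- steps that have been proposed: initiator -> 2 initiating radical; substrate + initiating radical -> capped initiator + first chain carrier; partner + first chain carrier -> target + second chain carrier; substrate + second chain carrier -> released group + first chain carrier; first chain carrier -> ended carrier; 2 first chain carrier -> ended chains A; 2 second chain carrier -> ended chains B; partner -> decomposed reagent; 2 substrate -> self-condensation product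
- additions bring no volume worth counting

- target, in percent of the substrate first charged, at 80 min
- what to do for the largest gain in target; "none" if nothing gains more than 2 percentage points (spring / autumn / dawn / dusk / none)
- target present, with what was taken out counted in, in percent of the substrate first charged, after dawn
- target present, with what was taken out counted in, in percent of the substrate first charged, after dusk

In Tuesday's flask, target reads 77.4%, 78.0% and 77.8% from 40.0 min on, a mean of 77.7%. The partner charged equals 95.0% of the substrate, and each target takes one partner. Substrate still reads 20.9% at 80.0 min, so this reckoning treats partner as the limiting reagent and expects about 77.7% at 80 min. Spring, autumn and dawn add no partner, so K gives them no gain. Dusk adds partner worth 77.7% of the substrate at the same K, more than the free substrate, so substrate becomes the bound, with a ceiling of 98.6% on this reckoning.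

The forecast gives 77.7% now, dusk as the best choice, 77.8% after dawn and 96% after dusk, which is below that ceiling. Its ground is: “The sharp stop points to partner running out, not to initiator dying.”

The flask gives 77.9% now, and dusk is best with a gain of 17 percentage points. Dawn ends at 77.9% and dusk at 95.0%.

    initiator → 2 initiating radical (k = 0.0172 min⁻¹, Ea = 96.0 kJ mol⁻¹)
    substrate + initiating radical → capped initiator + first chain carrier (k = 29400 L mol⁻¹ s⁻¹, Ea = 38.0 kJ mol⁻¹)
    partner + first chain carrier → target + second chain carrier (k = 15000 L mol⁻¹ s⁻¹, Ea = 38.0 kJ mol⁻¹)
    substrate + second chain carrier → released group + first chain carrier (k = 1.81 × 10⁵ L mol⁻¹ min⁻¹, Ea = 38.0 kJ mol⁻¹)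
    first chain carrier → ended carrier (k = 22.5 min⁻¹, Ea = 75.0 kJ mol⁻¹)
    2 first chain carrier → ended chains A (k = 1.40 × 10⁶ L mol⁻¹ s⁻¹, Ea = 11.0 kJ mol⁻¹)
    2 second chain carrier → ended chains B (k = 1.00 × 10⁶ L mol⁻¹ s⁻¹, Ea = 8.00 kJ mol⁻¹)
    partner → decomposed reagent (k = 0.0264 min⁻¹, Ea = 89.0 kJ mol⁻¹)
    2 substrate → self-condensation product (k = 7.39 × 10⁻⁴ L mol⁻¹ min⁻¹, Ea = 90.0 kJ mol⁻¹)
    (constants at 60 °C)

A neighbouring flask, charged with 0.076 M of partner and otherwise the same, has partner worth 38.0% of the substrate, so K predicts 31.1% of target. That neighbour holds 34.4% of target at 80.0 min, with partner at 0% and substrate at 63.8%. It therefore keeps 90.6% of its partner as target, more than the 81.8% read from Tuesday's runs. Decomposed reagent in the neighbour stands at 0.00716 M, against 0.0341 M in Tuesday's flask.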